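Read the coupling of first end groups with second end groups into links by its rate, and ask what each flask does to that rate.

| setting | Sunday's | Saturday's | Tuesday's | Friday's | Thursday's |
|---|---|---|---|---|---|
| first end groups | 0.40 M (fed, over 80 min) | 0.40 M | 0.40 M | 0.40 M (fed, over 12 h) | 0.40 M (fed, over 12 h) |
| second end groups | 0.380 M | 0.380 M | 0.380 M (fed, over 12 h) | 0.380 M | 0.380 M |
| temperature | 0 °C |  | 0 °C |  | 0 °C |
| time | 30 h | 30 h | 30 h | 30 h | 30 h |
| remark | all else is in the flask from the start; the feed brings no volume worth counting | everything together at the start at −40 °C, warmed to 0 °C at 12 h | all else is in the flask from the start; the feed brings no volume worth counting | the addition at −40 °C, then warmed to 0 °C; the feed brings no volume worth counting | all else is in the flask from the start; the feed brings no volume worth counting |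

- which flask leads in amount of links, in percent of the first end groups charged ("all alike" within 1.5 percentage points) (Sunday's / Saturday's / Tuesday's / Friday's / Thursday's / all alike)
- how much links is there at the end, in percent of the first end groups charged: Sunday's
- how much links is there at the end, in percent of the first end groups charged: Saturday's
- how much links is there at the end, in percent of the first end groups charged: Tuesday's
- how much links is there at the end, in percent of the first end groups charged: Friday's
- how much links is there at the end, in percent of the first end groups charged: Thursday's

- for links the crystals are counted in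
- as a solid, counted per litre of solution: crystals
- all constants are for 0 °C and move with temperature by the activation energies and enthalpies

    first end groups + second end groups → links (k1 = 6.1 × 10⁻⁵ M⁻¹ s⁻¹, Ea1 = 61.0 kJ mol⁻¹)
    crystals ⇌ links, rate k2*(cs2 - [links]) while solid is left; crystals form when [links] > cs2 (cs2 = 24 mM, k2 = 3.0 × 10⁻⁴ s⁻¹)
    links ⇌ isomer of the product (K3 = 0.69, k3 = 2.3 × 10⁻⁵ s⁻¹, Ea3 = 97.0 kJ mol⁻¹, ΔH3 = 31.0 kJ mol⁻¹)
    (constants at 0 °C)

Let k be the rate constant of the coupling, 6.1 × 10⁻⁵ M⁻¹ s⁻¹, and let cA and cB be the charges. With everything present at 0 °C, the start rate is s = k cA cB = 33.4 mM h⁻¹. We carry one quantity, the start-rate time τ: the time the start rate would need to use up the first end groups charged, τ = cA/s = 12.0 h. The flasks run 30 h, longer than τ, so the slowing of the rate is what we must reckon.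

Cold slows it first. At −40 °C the rate is multiplied by 0.00997, so 12 h there counts as 0.120 h at 0 °C, and we drop those hours. That leaves Saturday's and Friday's with warm hours w = 18.0 h. Feeding comes second. During a steady feed, the rate grows in step with the amount fed, so a feed costs half its length. This gives w = 24.0 h for Tuesday's and Thursday's, and 29.3 h for Sunday's.

Consumption comes third. With a share x of the first end groups coupled, the rate carries the factors 1 − x and 1 − ax, where a = cA/cB = 1.05; the second end groups are the limiting reagent. Accumulated, this gives x = (1 − E)/(1 − aE), with E = exp(−(1 − a)w/τ). So x is 69.7% for Sunday's, 65.5% for Tuesday's and Thursday's, and 59.1% for Saturday's and Friday's. On Sunday's the two factors end at 30.3% and 26.8% by this reckoning.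

We reckon the isomer of the product as the equilibrium constant 0.69 times a dissolved level of links of 24 mM, which is 4.14% of the first end groups charged. By this reckoning links come to 65.5% for Sunday's, 54.9% for Saturday's, 61.4% for Tuesday's, 54.9% for Friday's and 61.4% for Thursday's, with Sunday's ahead.

The forecast names Sunday's, with 65% there, 54% for Saturday's, 60.2% for Tuesday's, 53.9% for Friday's and 60.3% for Thursday's. It holds that “the end amount is set mostly by how long both partners are together”. It takes about 5 percentage points for the isomer where we take 4.14%, and about 5 h as the cost of a 12 h feed where we take 6.00 h.

The simulation gives Sunday's ahead: 64.9% for Sunday's, 54.4% for Saturday's, 60.1% for Tuesday's, 54.3% for Friday's and 60.2% for Thursday's.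

Friday's had 1.50 start-rate times of warm hours, and our 40.9% of first end groups left stands against 40.8% in the flask. Now give Friday's 0.95 M of second end groups, all else held. Then τ becomes 4.79 h, shorter, and the warm hours count 3.76 such times. With a = 0.421, the same formula leaves 6.90% of the first end groups. That flask holds 6.87% of them, and links stand at 87.8%.

(The constants used here are those of an exercise; no experiment stands behind them.)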